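At early times in red, D can reach X in one step, while E lies two steps from D, by way of L.

| flask | D | time | remark |
|---|---|---|---|
| red | 0.80 M | 10 min | everything together in a closed stirred flask, run for 10 min |
| green | 0.80 M |  | a single well-mixed tank run continuously and read at steady state, 100 min in it on average |
| grey | 0.80 M |  | one stirred flow tank at steady state, fed with the mixture as stated, mean residence time 10 min |

- the set-up with the highest share of Z in all that became Z or J, at the outlet or at the end ("none" if the first two lie within 2 percentage points) (red / green / grey / none)
- share of Z in all that became Z or J, at the outlet or at the end, red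
- share of Z in all that became Z or J, at the outlet or at the end, green
- share of Z in all that became Z or J, at the outlet or at the end, grey

    L ⇌ X (K1 = 0.36, k1 = 0.043 min⁻¹)
    L ⇌ E (K2 = 1.8, k2 = 0.092 min⁻¹)
    D ⇌ G (K3 = 1.0, k3 = 0.50 min⁻¹)
    X ⇌ D (k4 = 0.14 min⁻¹)
    E → Z (k5 = 0.12 min⁻¹)
    X → J (k6 = 0.082 min⁻¹)
    D ⇌ L (K7 = 0.55, k7 = 0.23 min⁻¹)

Every step is first order, so I reckon per unit of [D]. The back step of X ⇌ D carries D directly to X, at 0.0277 min⁻¹. In a steady tank, each intermediate's inflow equals its outflow. That outflow is the sum of its exit constants plus the flushing rate, the inverse of the mean residence time. The sums before flushing are 0.171 min⁻¹ for E, 0.341 min⁻¹ for X and 0.553 min⁻¹ for L.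

Now I turn the question round. For grey to beat green, flushing would have to cost X more than E, which asks for E's sum to stand above X's. Here E's sum is half of X's, so I expect slow flow to favour Z.

For green I first ignore the returns into L. That gives [L]/[D] = 0.408, [X]/[D] = 0.129 and [E]/[D] = 0.207. I put these back as returns and go round once, so [L]/[D] becomes 0.455. The selectivity factor W is Z's rate over J's rate at steady state, 0.12 min⁻¹[E] over 0.082 min⁻¹[X]. For green it comes to 2.51, so the share is 71.5 %.

Grey, with a mean residence time equal to red's run time, goes the same way: [L]/[D] = 0.379, W = 1.89, share 65.4 %. Grey's outlet mixes short stays with long ones, while red's contents all share one age, so I put red below 65.4 %. My choice is green.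

The forecast says green, with 61.3 % for red, 71.6 % for green and 65.4 % for grey, starting from “Every step is first order”. The simulation gives 61.3 % for red, 71.6 % for green and 65.4 % for grey, so green is best.

Green's result, turned into a factor, is 2.52, against my 2.51. Red stands 4.1 percentage points under grey. The neighbour is the red flask read at 40 min. It is no tank, but I reckon a tank with that mean residence time beside it: [L]/[D] comes to 0.440 and W to 2.37, lower than green's, which makes that tank's share 70.3 %. The neighbour flask holds 29.5 % Z and 12.4 % J, in percent of the D charged, and its share reads 70.5 %.

The numbers come from no measurement, and the outcome is calculated.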